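The route closes the cyclohexane of the target at the C1–C6 bond (quinic acid numbering). C6 sits between the tertiary carbinol C1 and the carbinol C5, a 1,3-dioxygenated array that becomes an aldol retron once C5 is a ketone. A samarium Reformatsky-type aldol of an acyclic bromomethyl ketone onto its own α-keto ester therefore forms the ring and the C1 stereocentre in one operation. The cis-acetonide on O3/O4, taken from D-erythronolactone, chelates samarium and directs the addition. Hydroxyl-directed reduction sets C5, lactonisation gives 1,5-quinide, and O3 then O4 are acylated before acid unmasking.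

Key step: step 7

Remark: quinic acid numbering is used throughout: C1 carries OH and CO2H, O3 is cis to O4 and to the C1 hydroxyl, O5 is trans to O4 and cis to the carboxyl.

Step 1
Reactants: 1 2,3-O-isopropylidene-D-erythronolactone
Product: 2 2,3-O-isopropylidene-D-erythrofuranose (lactol, anomer mixture)
Conditions: iBu2AlH (1.1 equiv), CH2Cl2, −78 °C; aq. KNaC4H4O6 work-up
Reagents that add atoms: none
Why: Lactone-to-lactol reduction: at −78 °C the tetrahedral aluminium hemiacetal from iBu2AlH is stable, so over-reduction is avoided and both acetonide-bearing stereocentres are untouched.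

Step 2
Reactants: 2 2,3-O-isopropylidene-D-erythrofuranose
Product: 3 [(4R,5S)-5-ethynyl-2,2-dimethyl-1,3-dioxolan-4-yl]methanol
Conditions: dimethyl (1-diazo-2-oxopropyl)phosphonate (1.5 equiv), K2CO3, MeOH, 0 °C to rt
Reagents that add atoms: dimethyl (1-diazo-2-oxopropyl)phosphonate, CC(=O)C(=[N+]=[N-])P(=O)(OC)OC
Why: Seyferth–Gilbert homologation (Ohira–Bestmann variant) acts on the open hydroxy-aldehyde tautomer of the lactol and turns CHO into C≡CH under mild carbonate conditions, which should leave the adjacent stereocentre unchanged and frees the primary hydroxyl.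

Step 3
Reactants: 3 [(4R,5S)-5-ethynyl-2,2-dimethyl-1,3-dioxolan-4-yl]methanol
Product: 4 (4S,5S)-4-ethynyl-5-(iodomethyl)-2,2-dimethyl-1,3-dioxolane
Conditions: PPh3, imidazole, I2, CH2Cl2, 0 °C to rt
Reagents that add atoms: iodine, I-I
Why: Appel-type iodination (Garegg–Samuelsson conditions) converts the primary alcohol into the iodide by SN2 at a non-stereogenic carbon, and neither the alkyne nor the acetonide reacts.

Step 4
Reactants: 4 (4S,5S)-4-ethynyl-5-(iodomethyl)-2,2-dimethyl-1,3-dioxolane; 5 ethyl 1,3-dithiane-2-carboxylate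
Product: 6 ethyl 2-{[(4R,5S)-5-ethynyl-2,2-dimethyl-1,3-dioxolan-4-yl]methyl}-1,3-dithiane-2-carboxylate
Conditions: 5 (1.3 equiv), NaH (1.25 equiv), DMF, 0 °C; then 4, rt to 60 °C
Reagents that add atoms: none
Why: Corey–Seebach-type alkylation of the soft, weakly basic sodium anion of the dithiane ester (a glyoxylate acyl-anion equivalent) displaces the primary iodide by SN2, and the anion is not basic enough to deprotonate the alkyne or to favour E2.

Step 5
Reactants: 6 ethyl 2-{[(4R,5S)-5-ethynyl-2,2-dimethyl-1,3-dioxolan-4-yl]methyl}-1,3-dithiane-2-carboxylate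
Product: 7 ethyl 3-[(4R,5S)-5-(bromoethynyl)-2,2-dimethyl-1,3-dioxolan-4-yl]-2-oxopropanoate
Conditions: NBS (5 equiv), AgNO3 (0.2 equiv), 2,6-lutidine, acetone–H2O (9:1), 0 °C, short reaction time
Reagents that add atoms: N-bromosuccinimide, O=C1CCC(=O)N1Br; water, O
Why: NBS carries out two known reactions in one flask, the oxidative hydrolysis of the 1,3-dithiane to the α-keto ester (Corey–Erickson dethioketalisation) and the AgNO3-catalysed bromination of the terminal alkyne, while the lutidine buffer, low temperature and short time protect the acetonide and the enolisable keto ester.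

Step 6
Reactants: 7 ethyl 3-[(4R,5S)-5-(bromoethynyl)-2,2-dimethyl-1,3-dioxolan-4-yl]-2-oxopropanoate
Product: 8 ethyl 3-[(4R,5R)-5-(bromoacetyl)-2,2-dimethyl-1,3-dioxolan-4-yl]-2-oxopropanoate
Conditions: Ph3PAuNTf2 (5 mol %), H2O (5 equiv), 1,2-dichloroethane, rt
Reagents that add atoms: water, O
Why: Gold-catalysed hydration of a 1-bromoalkyne: π-activation by monovalent gold directs water to the carbon remote from bromine, so that the bromomethyl ketone forms regioselectively under neutral conditions tolerated by the acetonide and the keto ester.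

Step 7
Reactants: 8 ethyl 3-[(4R,5R)-5-(bromoacetyl)-2,2-dimethyl-1,3-dioxolan-4-yl]-2-oxopropanoate
Product: 10 ethyl (1S,3R,4R)-1-hydroxy-3,4-(isopropylidenedioxy)-5-oxocyclohexane-1-carboxylate, via samarium enolate 9 (not isolated)
Conditions: SmI2 (2.2 equiv, 0.1 M in THF) added slowly to 8, THF, −78 °C, no proton source; sat. aq. NH4Cl at −78 °C
Reagents that add atoms: none
Why: Two single-electron transfers from divalent samarium cleave the C–Br bond of 8 and give the trivalent samarium enolate 9 regiospecifically at C6, which adds to the α-keto ester carbonyl C1 in an intramolecular aldol. The closest known reaction type is the SmI2-promoted intramolecular aldol of α-bromo ketones (samarium Reformatsky reaction). The only ring closed is the cyclohexanone, in the 6-(enolendo)-exo-trig mode. The new stereocentre C1 is controlled by chelation: samarium on the enolate oxygen is also held by the adjacent dioxolane oxygen O4, which fixes C4–O4 in the enolate plane (equatorial in the chair) and pushes the cis-fused O3 axial; the keto-ester oxygen can then join the same metal only from an axial position syn to O3 with the ester equatorial, so the C1 hydroxyl should end cis to O3 and O4 (1S). The step needs chemoselective reduction of C–Br in the presence of the α-keto ester and the α-alkoxy ketone, secured by the much faster dissociative electron transfer to the α-bromo ketone, by slow addition of two equivalents at −78 °C and by the absence of proton donors; it also needs the facial selectivity at C1, secured by the cis-acetonide. No base is present, so the β-alkoxy keto ester cannot eliminate, and the cold quench prevents retro-aldol.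

Step 8
Reactants: 10 ethyl (1S,3R,4R)-1-hydroxy-3,4-(isopropylidenedioxy)-5-oxocyclohexane-1-carboxylate
Product: 11 ethyl 3,4-O-isopropylidenequinate
Conditions: Me4NBH(OAc)3 (5 equiv), MeCN–AcOH (1:1), −25 °C
Reagents that add atoms: none
Why: Evans–Saksena reduction: the C1 hydroxyl exchanges onto boron and delivers hydride intramolecularly to the C5 ketone from its own face, so that the new C5 hydroxyl is anti to O1 and trans to O4 as in (−)-quinic acid, while esters and acetonide are inert to the triacetoxyborohydride.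

Step 9
Reactants: 11 ethyl 3,4-O-isopropylidenequinate
Product: 13 1,5-quinide (quinic acid 1,5-lactone), via ethyl quinate 12 (not isolated)
Conditions: TFA–H2O (9:1), 0 °C to rt; evaporate; TsOH·H2O (5 mol %), toluene–DMF (10:1), reflux, Dean–Stark
Reagents that add atoms: none
Why: Acid hydrolysis of the acetonide followed by acid-catalysed lactonisation (intramolecular transesterification with removal of ethanol) gives the bicyclic γ-lactone, which can form because the ester and the C5 hydroxyl are cis, and which masks the carboxyl and O5 in one operation.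

Step 10
Reactants: 14 caffeic acid
Product: 15 (E)-3,4-diacetoxycinnamic acid
Conditions: Ac2O (3 equiv), pyridine, rt; aq. HCl work-up
Reagents that add atoms: acetic anhydride, CC(=O)OC(C)=O
Why: Phenol acetylation with acetic anhydride and pyridine; the mixed anhydride formed at the carboxyl is hydrolysed on aqueous work-up, and the (E)-alkene is not affected.

Step 11
Reactants: 13 1,5-quinide; 15 (E)-3,4-diacetoxycinnamic acid
Product: 17 3-O-[(E)-3,4-diacetoxycinnamoyl]-1,5-quinide, via 3,4-diacetoxycinnamoyl chloride 16 (not isolated)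
Conditions: 15, (COCl)2, DMF (cat.), CH2Cl2, rt, evaporate; then 13 (1.0 equiv), pyridine–CH2Cl2, −30 °C to 0 °C
Reagents that add atoms: none
Why: Acyl chloride formation (oxalyl chloride with catalytic DMF) followed by regioselective esterification: in the lactone-locked chair the 3-hydroxyl is equatorial and least hindered, the 4-hydroxyl is axial and the 1-hydroxyl is tertiary, so one equivalent of 16 at low temperature should acylate O3.

Step 12
Reactants: 18 p-coumaric acid
Product: 19 (E)-4-acetoxycinnamic acid
Conditions: Ac2O (2 equiv), pyridine, rt; aq. HCl work-up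
Reagents that add atoms: acetic anhydride, CC(=O)OC(C)=O
Why: Phenol acetylation as in step 10, with hydrolysis of any mixed anhydride on work-up.

Step 13
Reactants: 17 3-O-[(E)-3,4-diacetoxycinnamoyl]-1,5-quinide; 19 (E)-4-acetoxycinnamic acid
Product: 21 3-O-[(E)-3,4-diacetoxycinnamoyl]-4-O-[(E)-4-acetoxycinnamoyl]-1,5-quinide, via 4-acetoxycinnamoyl chloride 20 (not isolated)
Conditions: 19, (COCl)2, DMF (cat.), CH2Cl2, rt, evaporate; then 17, pyridine, DMAP (0.2 equiv), CH2Cl2, 0 °C to rt
Reagents that add atoms: none
Why: Esterification of the remaining secondary (axial) 4-hydroxyl with the acyl chloride under DMAP catalysis; the tertiary, lactone-flanked 1-hydroxyl is too hindered to compete at room temperature.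

Step 14
Reactants: 21 3-O-[(E)-3,4-diacetoxycinnamoyl]-4-O-[(E)-4-acetoxycinnamoyl]-1,5-quinide
Product: 22 3-O-caffeoyl-4-O-(p-coumaroyl)quinic acid, (1R,3R,4S,5R)-configured target
Conditions: 2 M aq. HCl–THF (1:3), rt, several days with monitoring
Reagents that add atoms: water, O
Why: Acid-catalysed hydrolysis cleaves the three phenolic acetates and opens the strained γ-lactone to the hydroxy acid, while the two conjugated cinnamate esters are much less reactive and acyl migration, which is base-promoted, is suppressed at low pH.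

Compound list
1 | 2,3-O-isopropylidene-D-erythronolactone, (3aR,6aR) | CC1(C)O[C@H]2C(=O)OC[C@H]2O1 | starting material
2 | 2,3-O-isopropylidene-D-erythrofuranose (lactol, anomer mixture) | CC1(C)O[C@H]2C(O)OC[C@H]2O1 | intermediate
3 | [(4R,5S)-5-ethynyl-2,2-dimethyl-1,3-dioxolan-4-yl]methanol | CC1(C)O[C@@H](C#C)[C@@H](CO)O1 | intermediate
4 | (4S,5S)-4-ethynyl-5-(iodomethyl)-2,2-dimethyl-1,3-dioxolane | CC1(C)O[C@@H](C#C)[C@@H](CI)O1 | intermediate
5 | ethyl 1,3-dithiane-2-carboxylate | CCOC(=O)C1SCCCS1 | starting material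
6 | ethyl 2-{[(4R,5S)-5-ethynyl-2,2-dimethyl-1,3-dioxolan-4-yl]methyl}-1,3-dithiane-2-carboxylate | CC1(C)O[C@@H](C#C)[C@@H](CC2(C(=O)OCC)SCCCS2)O1 | intermediate
7 | ethyl 3-[(4R,5S)-5-(bromoethynyl)-2,2-dimethyl-1,3-dioxolan-4-yl]-2-oxopropanoate | CC1(C)O[C@@H](C#CBr)[C@@H](CC(=O)C(=O)OCC)O1 | intermediate
8 | ethyl 3-[(4R,5R)-5-(bromoacetyl)-2,2-dimethyl-1,3-dioxolan-4-yl]-2-oxopropanoate | CC1(C)O[C@@H](C(=O)CBr)[C@@H](CC(=O)C(=O)OCC)O1 | intermediate
9 | diiodosamarium enolate of the methyl ketone derived from 8 (trivalent samarium, not isolated) | CC1(C)O[C@@H](C(=C)O[Sm](I)I)[C@@H](CC(=O)C(=O)OCC)O1 | intermediate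
10 | ethyl (1S,3R,4R)-1-hydroxy-3,4-(isopropylidenedioxy)-5-oxocyclohexane-1-carboxylate (C1 hydroxyl cis to the acetonide oxygens) | CC1(C)O[C@H]2C(=O)C[C@](O)(C(=O)OCC)C[C@H]2O1 | intermediate
11 | ethyl 3,4-O-isopropylidenequinate (configuration of (−)-quinic acid) | CC1(C)O[C@H]2[C@H](O)C[C@](O)(C(=O)OCC)C[C@H]2O1 | intermediate
12 | ethyl quinate (not isolated) | O[C@H]1[C@H](O)C[C@](O)(C(=O)OCC)C[C@H]1O | intermediate
13 | 1,5-quinide (lactone between the carboxyl and O5; free 1-, 3- and 4-hydroxyls) | O[C@H]1[C@H]2C[C@](O)(C(=O)O2)C[C@H]1O | intermediate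
14 | caffeic acid | OC(=O)/C=C/c1ccc(O)c(O)c1 | starting material
15 | (E)-3,4-diacetoxycinnamic acid | CC(=O)Oc1ccc(/C=C/C(=O)O)cc1OC(C)=O | intermediate
16 | (E)-3,4-diacetoxycinnamoyl chloride (not isolated) | CC(=O)Oc1ccc(/C=C/C(=O)Cl)cc1OC(C)=O | intermediate
17 | 3-O-[(E)-3,4-diacetoxycinnamoyl]-1,5-quinide | O[C@H]1[C@H]2C[C@](O)(C(=O)O2)C[C@H]1OC(=O)/C=C/c1ccc(OC(C)=O)c(OC(C)=O)c1 | intermediate
18 | p-coumaric acid | OC(=O)/C=C/c1ccc(O)cc1 | starting material
19 | (E)-4-acetoxycinnamic acid | CC(=O)Oc1ccc(/C=C/C(=O)O)cc1 | intermediate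
20 | (E)-4-acetoxycinnamoyl chloride (not isolated) | CC(=O)Oc1ccc(/C=C/C(=O)Cl)cc1 | intermediate
21 | 3-O-[(E)-3,4-diacetoxycinnamoyl]-4-O-[(E)-4-acetoxycinnamoyl]-1,5-quinide | O=C(/C=C/c1ccc(OC(C)=O)cc1)O[C@H]1[C@H]2C[C@](O)(C(=O)O2)C[C@H]1OC(=O)/C=C/c1ccc(OC(C)=O)c(OC(C)=O)c1 | intermediate
22 | 3-O-caffeoyl-4-O-(p-coumaroyl)quinic acid, (1R,3R,4S,5R) | O=C(/C=C/c1ccc(O)cc1)O[C@H]1[C@H](O)C[C@](O)(C(=O)O)C[C@H]1OC(=O)/C=C/c1ccc(O)c(O)c1 | target

Total step count: 14. Longest linear sequence: 12 (steps 1 to 9, then 11, 13 and 14); steps 10 and 12 prepare the two acyl donors.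

Steps most likely to fail

Step 7 (key step). Electron transfer to the α-keto ester may compete with C–Br cleavage (ketyl formation, pinacol coupling, over-reduction). Chelate control may also be incomplete, so that part of the material closes on the other face of C1. The fallback sets out from 8: zinc dust in aq. NH4Cl–THF removes the bromine and gives ethyl 3-[(4R,5R)-5-acetyl-2,2-dimethyl-1,3-dioxolan-4-yl]-2-oxopropanoate F1. F1 is then cyclised by a direct, non-reductive aldol under soft enolisation (MgBr2·OEt2, iPr2NEt, CH2Cl2, −20 °C). Magnesium bound to the ketone oxygen and to O4 should direct kinetic deprotonation to the methyl group and hold the same chelated chair. The fallback returns to the route at 10.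

Step 4. Substitution at the β-branched, β-oxygenated primary carbon may be slow, and E2 loss of iodide to an exocyclic enol ether may take over on heating. The fallback sets out from 4 and uses the far more nucleophilic parent dithiane anion in stages. The alkyne is silylated (LiN(SiMe3)2, Me3SiCl, THF, −78 °C) to (4S,5S)-4-(iodomethyl)-2,2-dimethyl-5-[(trimethylsilyl)ethynyl]-1,3-dioxolane F2. The iodide is displaced with 2-lithio-1,3-dithiane (THF–DMPU, −78 to −20 °C) to give 2-{[(4R,5S)-2,2-dimethyl-5-[(trimethylsilyl)ethynyl]-1,3-dioxolan-4-yl]methyl}-1,3-dithiane F3. The dithiane is lithiated (n-BuLi) and acylated with ethyl chloroformate to give ethyl 2-{[(4R,5S)-2,2-dimethyl-5-[(trimethylsilyl)ethynyl]-1,3-dioxolan-4-yl]methyl}-1,3-dithiane-2-carboxylate F4. F4 is submitted to the conditions of step 5, where NBS/AgNO3 also effects bromodesilylation of the alkynylsilane, so the fallback returns to the route at 7.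

Step 11. Discrimination between the equatorial 3-hydroxyl and the axial 4-hydroxyl may be poor, with diacylation or acylation at O4 as competing processes. The fallback sets out from 13 and fixes the order with a protecting group. Silylation of the most reactive hydroxyl (TBSCl, imidazole, DMF, 0 °C) gives 3-O-(tert-butyldimethylsilyl)-1,5-quinide F5. Acylation of O4 with 20 (pyridine, DMAP) gives 4-O-[(E)-4-acetoxycinnamoyl]-3-O-(tert-butyldimethylsilyl)-1,5-quinide F6. Desilylation under acidic fluoride conditions (HF·pyridine, THF, 0 °C) gives 4-O-[(E)-4-acetoxycinnamoyl]-1,5-quinide F7. Acylation of the freed 3-hydroxyl with 16 then returns to the route at 21.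

Further compounds
F1 | step 7 | ethyl 3-[(4R,5R)-5-acetyl-2,2-dimethyl-1,3-dioxolan-4-yl]-2-oxopropanoate | CC1(C)O[C@@H](C(C)=O)[C@@H](CC(=O)C(=O)OCC)O1
F2 | step 4 | (4S,5S)-4-(iodomethyl)-2,2-dimethyl-5-[(trimethylsilyl)ethynyl]-1,3-dioxolane | CC1(C)O[C@@H](C#C[Si](C)(C)C)[C@@H](CI)O1
F3 | step 4 | 2-{[(4R,5S)-2,2-dimethyl-5-[(trimethylsilyl)ethynyl]-1,3-dioxolan-4-yl]methyl}-1,3-dithiane | CC1(C)O[C@@H](C#C[Si](C)(C)C)[C@@H](CC2SCCCS2)O1
F4 | step 4 | ethyl 2-{[(4R,5S)-2,2-dimethyl-5-[(trimethylsilyl)ethynyl]-1,3-dioxolan-4-yl]methyl}-1,3-dithiane-2-carboxylate | CC1(C)O[C@@H](C#C[Si](C)(C)C)[C@@H](CC2(C(=O)OCC)SCCCS2)O1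
F5 | step 11 | 3-O-(tert-butyldimethylsilyl)-1,5-quinide | O[C@H]1[C@H]2C[C@](O)(C(=O)O2)C[C@H]1O[Si](C)(C)C(C)(C)C
F6 | step 11 | 4-O-[(E)-4-acetoxycinnamoyl]-3-O-(tert-butyldimethylsilyl)-1,5-quinide | O=C(/C=C/c1ccc(OC(C)=O)cc1)O[C@H]1[C@H]2C[C@](O)(C(=O)O2)C[C@H]1O[Si](C)(C)C(C)(C)C
F7 | step 11 | 4-O-[(E)-4-acetoxycinnamoyl]-1,5-quinide | O=C(/C=C/c1ccc(OC(C)=O)cc1)O[C@H]1[C@H]2C[C@](O)(C(=O)O2)C[C@H]1O
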